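Minutes are the unit I count this flask in, so I begin by turning the first slope of the east run into a time.

| setting | east | west | south-east | north | north-east |
|---|---|---|---|---|---|
| Sbt | 0.400 M | 0.160 M | 0.400 M | 0.200 M | 0.400 M |
| Ptn | 1.20 M | 0.960 M | 1.80 M | 1.20 M | 1.20 M |
| time |  |  |  |  | 14 min |

| run | time / min | [Pdt] / M |
|---|---|---|
| east run | 0.80 | 0.0291 |
| east run | 1.6 | 0.0555 |
| east run | 2.4 | 0.0700 |
| east run | 3.2 | 0.0822 |
| east run | 4.0 | 0.0856 |
| east run | 4.8 | 0.0920 |
| east run | 5.6 | 0.0928 |
| west run | 0.80 | 0.0116 |
| west run | 1.6 | 0.0200 |
| west run | 2.4 | 0.0305 |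
| west run | 3.2 | 0.0360 |
| west run | 4.0 | 0.0408 |
| west run | 4.8 | 0.0434 |
| west run | 5.6 | 0.0492 |
| south-east run | 0.80 | 0.0366 |
| south-east run | 1.6 | 0.0654 |
| south-east run | 2.4 | 0.0835 |
| south-east run | 3.2 | 0.0907 |
| south-east run | 4.0 | 0.0980 |
| south-east run | 4.8 | 0.0994 |
| south-east run | 5.6 | 0.1012 |
| north run | 0.80 | 0.0151 |
| north run | 1.6 | 0.0307 |
| north run | 2.4 | 0.0395 |
| north run | 3.2 | 0.0489 |
| north run | 4.0 | 0.0526 |
| north run | 4.8 | 0.0577 |
| north run | 5.6 | 0.0576 |

(each reading ± 0.001 M)

1. the power of [Sbt] that the first rate follows, about the charge of the east run; measure it at two percent of Sbt made into Pdt (one fixed amount of Pdt, the same in the runs compared)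
2. the power of [Ptn] that the first rate follows, about the charge of the east run; measure it at two percent of Sbt made into Pdt
3. Pdt in the north-east run at 14 min, as a share of the Sbt charged

- Overall: Sbt + Ptn -> Pdt.
- Constant volume, constant temperature.
- Bound and free are read together.
- "The second partner" is Ptn.
- An order is taken over about fifteen percent of the charge, up and down.

Take a quarter of the Sbt charged and divide it by the first reading over its time:

clock = 2.75 min

This is my quarter clock, the time the first slope would need to turn a quarter of the Sbt charged into Pdt.

The east run holds 3.00 times as much Ptn as Sbt, so at the bench I would call it pseudo-first-order, with Sbt decaying over a lifetime of 4 clocks, 11.0 min. I test that rule against the east readings: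

at 2.4 min: rule 0.0784 M, reading 0.0700 M, ratio 0.893

at 5.6 min: rule 0.160 M, reading 0.0928 M, ratio 0.581

So the rule is already failing by the first of these times and is far off by the second. The last reading equals 7.73% of the Ptn charged but 23.2% of the Sbt charged, so Ptn turned into Pdt looks too small a loss to explain so hard a bend.

The north-east run has the east charge. The last east step gains 8.00 × 10⁻⁴ M, which is within the scatter, so I commit to about 23.2%. The readings at the first time, taken at one time and not at one fixed amount of Pdt, and over wider steps of charge than the question asks, give me rough orders of about 0.946 in [Sbt] and 0.566 in [Ptn].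

The forecast differs from my figures: 0.87 in [Sbt], 0.55 in [Ptn] and 24.5% for the north-east run, on the ground that “Some equilibrium or binding effect, or a dying active species, seems to cap the yield”.

The simulation gives 1.0 in [Sbt], 0.50 in [Ptn] and 23.6% for the north-east run.

    Sbt + Ptn ⇌ Pdt + Lvg (0.5568 /M/min, 3.456 /M/min)
    2 Ptn ⇌ Ptn2, settled at all times (10.00 /M)
    Sbt + Ptn ⇌ Sbt.Ptn, settled at all times (0.7190 /M)

At 14 min the north-east run has had 5.09 clocks, and the rule would put it at 72.0%, yet it stands at 23.6%. Taking away the parking of 2 Ptn as Ptn2 lifts that run from 23.6% to 37.6%, so this parking holds the yield down by 14 percentage points, which is 18% of what that run falls short of full conversion. In the south-east run the clock is 2.19 min, the rule puts the quarter at 2.52 min, and the flask reaches it at 4.85 min.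

All runs stem from a simulated flask with constants of no real substance, and the scatter is random.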